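**Plan**
Retrosynthetic cuts, in order: the two aryl O–CH3 bonds (O7 of units B and C); C3=C4 and O1–C2 of the pyranone of unit A; C5–C6 and C4a–C8a of the benzene ring of unit A; the bond from the C3 enol oxygen of unit B to the future C7 of unit A; C3=C4, O1–C2 and the C4 formyl carbon of unit B; the C8–C8' biaryl bond.
Enabling feature: in the benzene ring of unit A the ether oxygen on C7 is meta to the O1-bearing C8a and para to C4a. C8a–C8–C7–C6 is therefore a butadiene with two oxygens on C8a and the unit B enol oxygen on C7, and C4a–C5 with C4 is propynal.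
Forward order: unit C is bought as umbelliferone; a Negishi coupling sets the biaryl; N-acetylglycine closes the pyranone of unit B; Diels–Alder reaction and aromatisation close the benzene ring of unit A; Wittig olefination–lactonisation closes its pyranone; demethylation ends the route.
Stereochemistry: the target has no stereocentre, and the alkene geometries of the enol ether and the ketene acetal disappear into the aromatic ring.

Key step: step 11

Assumption: the target SMILES carries no descriptor for the hindered C8–C8' axis, so the axis is left uncontrolled and every unsymmetrical biaryl of the route is carried as the racemate.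

**Step 1**
Reactants: 1 umbelliferone (7-hydroxycoumarin)
Product: 2 iodophenol 7-hydroxy-8-iodocoumarin
Conditions: iodine (1.0 equiv), KI, 25% aq NH3, 0 °C to rt; acidified to precipitate the product
Reagents that add atoms: iodine, [I][I]
Why: Electrophilic aromatic iodination of the phenoxide should occur at C8, the position between O7 and the O1-bearing C8a that also reacts in aminomethylation and formylation of umbelliferone, and one equivalent of iodine limits attack at C6.

**Step 2**
Reactants: 2 iodophenol 7-hydroxy-8-iodocoumarin
Product: 3 iodide 8-iodo-7-methoxycoumarin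
Conditions: MeI, K2CO3, acetone, reflux
Reagents that add atoms: iodomethane, CI
Why: Williamson O-methylation of an acidic phenol leaves the lactone and the C–I bond untouched, and the methyl ether is chosen because it survives the Lewis acids of steps 4 and 5 and the hot aqueous acid of step 7.

**Step 3**
Reactants: 3 iodide 8-iodo-7-methoxycoumarin; 4 1,3-dimethoxybenzene
Product: 7 aryl coumarin 8-(2,6-dimethoxyphenyl)-7-methoxycoumarin, via 2,6-dimethoxyphenyllithium 5 (not isolated), via 2,6-dimethoxyphenylzinc chloride 6 (not isolated)
Conditions: 4, n-BuLi, THF, 0 °C to rt; ZnCl2, THF, rt; then 3, Pd2(dba)3 (2 mol %), RuPhos (8 mol %), THF, 70 °C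
Reagents that add atoms: none
Why: Directed ortho-lithiation between the two methoxy groups, transmetalation to zinc and Negishi cross-coupling should work because bulky electron-rich dialkylbiarylphosphines are the established ligands for tetra-ortho-substituted biaryls, the four ortho groups are small oxygens, and the base-free arylzinc leaves the lactone closed.

**Step 4**
Reactants: 7 aryl coumarin 8-(2,6-dimethoxyphenyl)-7-methoxycoumarin
Product: 8 aldehyde 2,4-dimethoxy-3-(7-methoxy-2-oxo-2H-chromen-8-yl)benzaldehyde
Conditions: Cl2CHOMe, TiCl4, CH2Cl2, −10 to 0 °C; then ice-cold 1 M HCl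
Reagents that add atoms: dichloromethyl methyl ether, COC(Cl)Cl; water, O
Why: In this Rieche formylation the dimethoxyphenyl ring is far more electron-rich than the TiCl4-complexed coumarin, its two activated positions (ortho to one methoxy group, para to the other) are equivalent by symmetry, and the first formyl group shuts off a second attack.

**Step 5**
Reactants: 8 aldehyde 2,4-dimethoxy-3-(7-methoxy-2-oxo-2H-chromen-8-yl)benzaldehyde
Product: 9 salicylaldehyde 2-hydroxy-4-methoxy-3-(7-methoxy-2-oxo-2H-chromen-8-yl)benzaldehyde
Conditions: BCl3 (1 M in CH2Cl2), CH2Cl2, −78 to 0 °C; then H2O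
Reagents that add atoms: none
Why: In this chelation-controlled ether cleavage BCl3 binds between the formyl oxygen and the neighbouring methoxy oxygen and chloride removes only that methyl group, so the two methoxy groups that mask O7 and O7' remain.

**Step 6**
Reactants: 9 salicylaldehyde 2-hydroxy-4-methoxy-3-(7-methoxy-2-oxo-2H-chromen-8-yl)benzaldehyde; 10 N-acetylglycine
Product: 11 enamide 3-acetamido-7,7'-dimethoxy-8,8'-bicoumarin
Conditions: Ac2O, NaOAc, 115 °C
Reagents that add atoms: none
Why: In this Perkin/Erlenmeyer–Plöchl-type condensation the glycine CH2, activated by Ac2O/NaOAc, condenses with the formyl group and the adjacent phenol oxygen is acylated to close the pyranone of unit B, which is the standard route from salicylaldehydes, including 3-substituted ones, to 3-acetamidocoumarins.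

**Step 7**
Reactants: 11 enamide 3-acetamido-7,7'-dimethoxy-8,8'-bicoumarin
Product: 13 enol 3-hydroxy-7,7'-dimethoxy-8,8'-bicoumarin, via 3-aminobicoumarin 12 (not isolated)
Conditions: 3 M aq HCl, 1,4-dioxane, reflux, N2
Reagents that add atoms: water, O
Why: Acid hydrolysis of the enamide removes the acetyl group, and the imine tautomer of amine 12 is then hydrolysed to the 3-hydroxy lactone, a standard conversion of 3-acetamidocoumarins that aryl methyl ethers survive and acetal protecting groups would not.

**Step 8**
Reactants: 13 enol 3-hydroxy-7,7'-dimethoxy-8,8'-bicoumarin; 14 methyl but-2-ynoate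
Product: 15 enol ether methyl (E)-3-[(7,7'-dimethoxy-8,8'-bicoumarin-3-yl)oxy]but-2-enoate
Conditions: 14 (2 equiv), Cs2CO3 (0.2 equiv), dry DMF, 60 °C
Reagents that add atoms: none
Why: In this base-catalysed oxa-Michael addition of a phenol-like enol (the only free OH) to an alkynoate, proton transfer from 13 regenerates the oxyanion, equilibration favours the E isomer with the aryloxy group trans to the ester, and phosphine catalysts are avoided because they would send the nucleophile to the γ-carbon.

**Step 9**
Reactants: 15 enol ether methyl (E)-3-[(7,7'-dimethoxy-8,8'-bicoumarin-3-yl)oxy]but-2-enoate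
Product: 16 diene 3-{[(3Z)-4-methoxy-4-(trimethylsilyloxy)buta-1,3-dien-2-yl]oxy}-7,7'-dimethoxy-8,8'-bicoumarin
Conditions: TMSOTf, Et3N, CH2Cl2, 0 °C; volatiles removed in vacuo, residue taken up in dry toluene and filtered under Ar, used at once
Reagents that add atoms: trimethylsilyl trifluoromethanesulfonate, C[Si](C)(C)OS(=O)(=O)C(F)(F)F
Why: In this soft enolisation, O-silylation of the ester carbonyl acidifies the γ-methyl group, which Et3N deprotonates to the vinylketene silyl acetal as in the conversion of 3-siloxycrotonates to 1-alkoxy-1,3-bis(siloxy)butadienes, and it is preferred to a lithium amide because no free dienolate arises that could expel the unit B enolate or add to a coumarin C4.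

**Step 10**
Reactants: 17 propargyl alcohol
Product: 18 propynal
Conditions: CrO3, H2SO4, H2O, 2–10 °C, about 50 mmHg, product swept into −78 °C traps; dried (MgSO4), redistilled, kept cold and free of base
Reagents that add atoms: none
Why: In this chromic acid oxidation of a primary propargylic alcohol, continuous removal of the volatile aldehyde prevents over-oxidation, and distillation gives material free of alcohol and water, either of which would desilylate 16.

**Step 11**
Reactants: 16 diene 3-{[(3Z)-4-methoxy-4-(trimethylsilyloxy)buta-1,3-dien-2-yl]oxy}-7,7'-dimethoxy-8,8'-bicoumarin; 18 propynal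
Product: 21 salicylaldehyde 4-[(7,7'-dimethoxy-8,8'-bicoumarin-3-yl)oxy]-2-hydroxybenzaldehyde, via cyclohexadiene cycloadduct 19 (not isolated), via aryl trimethylsilyl ether 20 (not isolated)
Conditions: 18 (3 equiv), toluene, 0 °C to rt (to 50 °C if needed); then 1 M HCl–THF, rt
Reagents that add atoms: none
Why: The CH2 terminus of 16 (future C6), made nucleophilic by the two ketene acetal oxygens and by the enol-ether oxygen of unit B, bonds to the unsubstituted β-carbon of 18 (future C5) slightly ahead of bond formation between the acetal carbon (C8a) and the formyl-bearing α-carbon (C4a), a polarised, asynchronous, normal-electron-demand Diels–Alder reaction that gives the 1,4-cyclohexadiene 19. The closest known reaction type is the regiospecific benzannulation of 1,1,3-trioxygenated butadienes (vinylketene acetals) with acetylenic aldehydes, ketones and esters. The benzene ring of unit A closes in the intermolecular (4+2) mode, C8a, C8, C7 and C6 coming from the diene and C5 and C4a from the ynal; the methoxy oxygen of the mixed acetal, more basic than the siloxy oxygen, then leaves together with a C6 proton in a 1,4-elimination to give the aryl silyl ether 20, and dilute acid frees the phenol of 21. No stereocentre is created for the target, since the acetal carbon of 19 is stereogenic only until aromatisation flattens it. Regioselectivity (formyl para to the aryloxy group and ortho to the new hydroxyl) follows from the matched polarisation of the two partners. Chemoselectivity for the C≡C bond over the formyl C=O and over the coumarin C3=C4 bonds is secured by excluding Lewis and Brønsted acids until the cycloaddition is over, which is why 16 is freed from triflate salts and 18 is distilled, and by the poor dienophilicity of the benzo-fused lactone alkenes.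

**Step 12**
Reactants: 21 salicylaldehyde 4-[(7,7'-dimethoxy-8,8'-bicoumarin-3-yl)oxy]-2-hydroxybenzaldehyde; 22 ethyl (triphenylphosphoranylidene)acetate
Product: 24 tricoumarin 7,7'-di-O-methyltriumbelletin, via E-hydroxycinnamate 23 (not isolated)
Conditions: 22 (1.3 equiv), N,N-diethylaniline, reflux (about 215 °C), N2
Reagents that add atoms: none
Why: Wittig olefination followed by thermal E-to-Z isomerisation and attack of the phenol oxygen on the ester carbonyl is the established one-pot conversion of salicylaldehydes to 3,4-unsubstituted coumarins, and the ethers and lactones present should tolerate neutral heating.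

**Step 13**
Reactants: 24 tricoumarin 7,7'-di-O-methyltriumbelletin
Product: 25 triumbelletin
Conditions: BBr3 (6 equiv), CH2Cl2, −78 °C to rt; then ice–water
Reagents that add atoms: none
Why: In this Lewis acid ether cleavage bromide attacks only the sp3 methyl carbons of the boron-complexed aryl methyl ethers, whereas the C3–O–C7 ether joins two sp2 carbons and the lactones only complex reversibly, as in the routine demethylation of 7-methoxycoumarins.

**Compound list**
1 | umbelliferone (7-hydroxy-2H-chromen-2-one) | O=c1ccc2ccc(O)cc2o1 | starting material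
2 | 7-hydroxy-8-iodocoumarin | O=c1ccc2ccc(O)c(I)c2o1 | intermediate
3 | 8-iodo-7-methoxycoumarin | COc1ccc2ccc(=O)oc2c1I | intermediate
4 | 1,3-dimethoxybenzene | COc1cccc(OC)c1 | starting material
5 | 2,6-dimethoxyphenyllithium | [Li]c1c(OC)cccc1OC | intermediate
6 | 2,6-dimethoxyphenylzinc chloride | Cl[Zn]c1c(OC)cccc1OC | intermediate
7 | 8-(2,6-dimethoxyphenyl)-7-methoxycoumarin | COc1cccc(OC)c1-c1c(OC)ccc2ccc(=O)oc12 | intermediate
8 | 2,4-dimethoxy-3-(7-methoxy-2-oxo-2H-chromen-8-yl)benzaldehyde | COc1ccc(C=O)c(OC)c1-c1c(OC)ccc2ccc(=O)oc12 | intermediate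
9 | 2-hydroxy-4-methoxy-3-(7-methoxy-2-oxo-2H-chromen-8-yl)benzaldehyde | COc1ccc(C=O)c(O)c1-c1c(OC)ccc2ccc(=O)oc12 | intermediate
10 | N-acetylglycine | CC(=O)NCC(=O)O | starting material
11 | 3-acetamido-7,7'-dimethoxy-8,8'-bicoumarin | CC(=O)Nc1cc2ccc(OC)c(-c3c(OC)ccc4ccc(=O)oc34)c2oc1=O | intermediate
12 | 3-amino-7,7'-dimethoxy-8,8'-bicoumarin | Nc1cc2ccc(OC)c(-c3c(OC)ccc4ccc(=O)oc34)c2oc1=O | intermediate
13 | 3-hydroxy-7,7'-dimethoxy-8,8'-bicoumarin | COc1ccc2cc(O)c(=O)oc2c1-c1c(OC)ccc2ccc(=O)oc12 | intermediate
14 | methyl but-2-ynoate | CC#CC(=O)OC | starting material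
15 | methyl (E)-3-[(7,7'-dimethoxy-8,8'-bicoumarin-3-yl)oxy]but-2-enoate | COC(=O)/C=C(\C)Oc1cc2ccc(OC)c(-c3c(OC)ccc4ccc(=O)oc34)c2oc1=O | intermediate
16 | 3-{[(3Z)-4-methoxy-4-(trimethylsilyloxy)buta-1,3-dien-2-yl]oxy}-7,7'-dimethoxy-8,8'-bicoumarin (ketene acetal drawn Z; its geometry has no bearing on the outcome) | C=C(Oc1cc2ccc(OC)c(-c3c(OC)ccc4ccc(=O)oc34)c2oc1=O)/C=C(/OC)O[Si](C)(C)C | intermediate
17 | propargyl alcohol | C#CCO | starting material
18 | propynal | C#CC=O | intermediate
19 | 4-[(7,7'-dimethoxy-8,8'-bicoumarin-3-yl)oxy]-6-methoxy-6-(trimethylsilyloxy)cyclohexa-1,4-diene-1-carbaldehyde (acetal carbon unassigned, transient) | COC1(O[Si](C)(C)C)C=C(Oc2cc3ccc(OC)c(-c4c(OC)ccc5ccc(=O)oc45)c3oc2=O)CC=C1C=O | intermediate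
20 | 4-[(7,7'-dimethoxy-8,8'-bicoumarin-3-yl)oxy]-2-(trimethylsilyloxy)benzaldehyde | C[Si](C)(C)Oc1cc(Oc2cc3ccc(OC)c(-c4c(OC)ccc5ccc(=O)oc45)c3oc2=O)ccc1C=O | intermediate
21 | 4-[(7,7'-dimethoxy-8,8'-bicoumarin-3-yl)oxy]-2-hydroxybenzaldehyde | O=Cc1ccc(Oc2cc3ccc(OC)c(-c4c(OC)ccc5ccc(=O)oc45)c3oc2=O)cc1O | intermediate
22 | ethyl (triphenylphosphoranylidene)acetate | CCOC(=O)C=P(c1ccccc1)(c1ccccc1)c1ccccc1 | starting material
23 | ethyl (E)-3-{4-[(7,7'-dimethoxy-8,8'-bicoumarin-3-yl)oxy]-2-hydroxyphenyl}acrylate | CCOC(=O)/C=C/c1ccc(Oc2cc3ccc(OC)c(-c4c(OC)ccc5ccc(=O)oc45)c3oc2=O)cc1O | intermediate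
24 | 7,7'-di-O-methyltriumbelletin, 7,7'-dimethoxy-3-[(2-oxo-2H-chromen-7-yl)oxy]-8,8'-bicoumarin | O=c1ccc2ccc(Oc3cc4ccc(OC)c(-c5c(OC)ccc6ccc(=O)oc56)c4oc3=O)cc2o1 | intermediate
25 | triumbelletin | O=c1ccc2ccc(Oc3cc4ccc(O)c(-c5c(O)ccc6ccc(=O)oc56)c4oc3=O)cc2o1 | target

**Step count**
Total steps: 13. Longest linear sequence: 12 (steps 1–9 and 11–13, from umbelliferone). Step 10 is a one-step side branch.

**Steps most likely to fail**

Step 9. The silyl triflate may be tied up by the two lactone carbonyls so that γ-deprotonation stays incomplete. The ammonium triflate may reprotonate the ketene acetal during isolation. The vinylogous carbonate may also fragment with release of the unit B enol. The fallback gives up the cycloaddition and makes the same C7–O bond by nucleophilic aromatic substitution. It sets out from 13, which with 4-fluoro-2-methoxybenzaldehyde (K2CO3, DMSO, 100 °C) should give 4-[(7,7'-dimethoxy-8,8'-bicoumarin-3-yl)oxy]-2-methoxybenzaldehyde F1, the fluoride being activated by the para formyl group. Chelation-controlled BCl3 cleavage of the methoxy group next to the formyl group, as in step 5, then returns to the route at 21.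

Step 11. The ynal may polymerise on contact with the nucleophilic diene or with traces of amine. The diene terminus may add to the formyl carbon (vinylogous Mukaiyama aldol or hetero-Diels–Alder pathway) instead of the triple bond. The diene may also lose its silyl group before it cycloadds. The fallback keeps the same two bonds but replaces the alkyne by an alkene dienophile with a leaving group. It sets out from 16, which with distilled 2-bromoacrolein (toluene, −20 °C to rt) should give 1-bromo-4-[(7,7'-dimethoxy-8,8'-bicoumarin-3-yl)oxy]-2-methoxy-2-(trimethylsilyloxy)cyclohex-3-ene-1-carbaldehyde F2 with the same regiochemistry. The C=C bond of this dienophile is a much better (4+2) partner than its C=O bond. Et3N then removes HBr, and the route is rejoined at 19, which aromatises to 21 under the acidic work-up of step 11.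

Step 3. Transmetalation and reductive elimination at a palladium centre bearing two 2,6-dioxygenated aryl groups may be slow. Reduction of the C–I bond and homocoupling of the zinc reagent would then take over. The fallback avoids a hindered cross-coupling and builds unit C onto a symmetrical biaryl. It sets out from 4, which is lithiated to 5 as in step 3 and oxidatively homocoupled with FeCl3 to 2,2',6,6'-tetramethoxybiphenyl F3. Rieche formylation with one equivalent of Cl2CHOMe/TiCl4 (unreacted F3 being recycled) should give 2,2',6,6'-tetramethoxybiphenyl-3-carbaldehyde F4. BCl3 then cleaves the methoxy group next to the formyl group to give 2-hydroxy-2',6,6'-trimethoxybiphenyl-3-carbaldehyde F5. Ylide 22 in refluxing N,N-diethylaniline passes through ethyl (E)-3-(2-hydroxy-2',6,6'-trimethoxybiphenyl-3-yl)acrylate F6 and lactonises, coming back to the route at 7.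

**Further compounds**
F1 | step 9 | 4-[(7,7'-dimethoxy-8,8'-bicoumarin-3-yl)oxy]-2-methoxybenzaldehyde | COc1cc(Oc2cc3ccc(OC)c(-c4c(OC)ccc5ccc(=O)oc45)c3oc2=O)ccc1C=O
F2 | step 11 | 1-bromo-4-[(7,7'-dimethoxy-8,8'-bicoumarin-3-yl)oxy]-2-methoxy-2-(trimethylsilyloxy)cyclohex-3-ene-1-carbaldehyde (mixture of stereoisomers, all centres lost on aromatisation) | COC1(O[Si](C)(C)C)C=C(Oc2cc3ccc(OC)c(-c4c(OC)ccc5ccc(=O)oc45)c3oc2=O)CCC1(Br)C=O
F3 | step 3 | 2,2',6,6'-tetramethoxybiphenyl | COc1cccc(OC)c1-c1c(OC)cccc1OC
F4 | step 3 | 2,2',6,6'-tetramethoxybiphenyl-3-carbaldehyde | COc1cccc(OC)c1-c1c(OC)ccc(C=O)c1OC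
F5 | step 3 | 2-hydroxy-2',6,6'-trimethoxybiphenyl-3-carbaldehyde | COc1cccc(OC)c1-c1c(OC)ccc(C=O)c1O
F6 | step 3 | ethyl (E)-3-(2-hydroxy-2',6,6'-trimethoxybiphenyl-3-yl)acrylate | CCOC(=O)/C=C/c1ccc(OC)c(-c2c(OC)cccc2OC)c1O
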